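## Retrosynthetic overview

- Late stage: the 6α-hydroxy-7-oxo-8(17)-ene array of ring B and the C1 isobutyrate are installed on a 7-hydroxy-cleroda-4(18)-ene.
- Key disconnection: the clerodane core arises from a labdane-type bicycle by the biogenetic backbone rearrangement (H-9→C8, CH3 C10→C9, H-5→C10, CH3 C4→C5). A CH2SiMe3 group on C4 ends the cascade as the 4(18)-alkene only.
- The bicycle comes from a polyene bicyclisation of an acyclic, oxygenated geranylgeranyl-type chain (C4–C5 bond first, then C10–C9), steered by the C1 and C7 carbinol centres.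
- The chain is joined from three pieces by two catalytic asymmetric alkenylzinc–aldehyde additions (C1–C10 and C7–C8). The C12/C13 pair comes from one anti-(hydroxymethyl)allylation.
- Ring order: butyrolactone (on the side-chain fragment), then ring A, then ring B (same operation as ring A); the rearrangement forms no further ring.

Assumption: clerodane numbering (C1–C20; lactone C15(=O)–O–C16) is used for every compound, acyclic ones included; α/β refer to the skeleton drawn with ring A on the left and H-10 of the target up (β); the target is (1R,5R,6R,9R,10R,12R,13R).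

## Route

Step 1
Reactants: 1 methyl 4,4-dimethoxybutanoate; 2 (trimethylsilyl)methylmagnesium chloride
Product: 5 4-[(trimethylsilyl)methyl]pent-4-enal, via tertiary carbinol 3 (not isolated), via acetal allylsilane 4 (not isolated)
Conditions: 2 (3 equiv), CeCl3 (3 equiv), THF, −78 °C → rt; then 10% aq. oxalic acid, THF, rt
Reagents that add atoms: water, O
Why: Double Grignard addition to the ester, then acid-induced Peterson elimination (Bunnelle allylsilane synthesis) and mild acetal hydrolysis; no stereocentre is formed.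

Step 2
Reactants: 6 pent-3-yn-1-ol
Product: 7 triethyl(pent-3-yn-1-yloxy)silane
Conditions: TESCl, imidazole, CH2Cl2, 0 °C
Reagents that add atoms: chlorotriethylsilane, CC[Si](Cl)(CC)CC
Why: Routine O-silylation; the primary TES ether is later oxidised directly to the aldehyde.

Step 3
Reactants: 7 triethyl(pent-3-yn-1-yloxy)silane; 5 4-[(trimethylsilyl)methyl]pent-4-enal
Product: 10 (3E,5R)-4-methyl-8-methylidene-1-(triethylsilyloxy)-9-(trimethylsilyl)non-3-en-5-ol, via alkenylzirconocene chloride 8 (not isolated), via alkenyl(methyl)zinc 9 (not isolated)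
Conditions: Cp2Zr(H)Cl (slight excess over 7), CH2Cl2, rt → 40 °C; Me2Zn, toluene, −65 °C; (−)-MIB (10 mol %), then 5, −30 °C; aq. NH4Cl
Reagents that add atoms: none
Why: syn-Hydrozirconation puts Zr on the methyl-bearing alkyne carbon (about 9:1 after equilibration, E-alkene), and Zr→Zn transmetalation followed by amino-alcohol-catalysed alkenylzinc addition (Wipf/Oppolzer type) sets C1 as R by Si-face attack under ligand control.

Step 4
Reactants: 10 (3E,5R)-4-methyl-8-methylidene-1-(triethylsilyloxy)-9-(trimethylsilyl)non-3-en-5-ol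
Product: 11 (3E,5R)-5-(tert-butyldimethylsilyloxy)-4-methyl-8-methylidene-1-(triethylsilyloxy)-9-(trimethylsilyl)non-3-ene
Conditions: TBSCl, imidazole, DMF, rt
Reagents that add atoms: tert-butylchlorodimethylsilane, CC(C)(C)[Si](C)(C)Cl
Why: Silylation of the allylic alcohol; a bulky silyl ether was chosen over an ester because an ester at C1 would trap the later C10 cation as a dioxolanylium ion.

Step 5
Reactants: 11 (3E,5R)-5-(tert-butyldimethylsilyloxy)-4-methyl-8-methylidene-1-(triethylsilyloxy)-9-(trimethylsilyl)non-3-ene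
Product: 12 (3E,5R)-5-(tert-butyldimethylsilyloxy)-4-methyl-8-methylidene-9-(trimethylsilyl)non-3-enal
Conditions: (COCl)2, DMSO, CH2Cl2, −78 → −40 °C; Et3N, −78 °C; cold work-up, used at once
Reagents that add atoms: none
Why: Swern conditions convert a primary TES ether directly into the aldehyde while the secondary TBS ether and the allylsilane survive; the β,γ-unsaturated aldehyde is not stored.

Step 6
Reactants: 6 pent-3-yn-1-ol; 13 4-ethenyl-1,3-dioxolan-2-one
Product: 15 (2R,3R)-2-ethenylhept-5-yne-1,3-diol, via pent-3-ynal 14 (not isolated)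
Conditions: [Ir(cod)Cl]2 (2.5 mol %), SEGPHOS (5 mol %, antipode that gives 2R,3R), 4-chloro-3-nitrobenzoic acid (10 mol %), Cs2CO3 (20 mol %), THF, 70 °C
Reagents that add atoms: none
Why: Transfer-hydrogenative anti-(hydroxymethyl)allylation (Krische type): the alcohol is dehydrogenated in situ, the allyl-iridium formed from 13 by decarboxylation adds through a closed chair transition state, and the chiral bisphosphine sets C12 and C13 together as the anti pair.

Step 7
Reactants: 15 (2R,3R)-2-ethenylhept-5-yne-1,3-diol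
Product: 16 (2R,3R)-1-(tert-butyldimethylsilyloxy)-2-ethenylhept-5-yn-3-ol
Conditions: TBSCl (1.05 equiv), imidazole, CH2Cl2, −20 °C
Reagents that add atoms: tert-butylchlorodimethylsilane, CC(C)(C)[Si](C)(C)Cl
Why: Selective silylation of the primary hydroxyl leaves the C12 hydroxyl free for acylation.

Step 8
Reactants: 16 (2R,3R)-1-(tert-butyldimethylsilyloxy)-2-ethenylhept-5-yn-3-ol
Product: 17 (2R,3R)-1-(tert-butyldimethylsilyloxy)-2-ethenylhept-5-yn-3-yl (2E)-2-methylbut-2-enoate
Conditions: tigloyl chloride, pyridine, DMAP (cat.), CH2Cl2, 0 °C → rt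
Reagents that add atoms: (2E)-2-methylbut-2-enoyl chloride, C/C=C(\C)C(=O)Cl
Why: Esterification with retention at C12; fixing the tiglate now prevents the C12 oxygen from competing for the lactone carbonyl later.

Step 9
Reactants: 17 (2R,3R)-1-(tert-butyldimethylsilyloxy)-2-ethenylhept-5-yn-3-yl (2E)-2-methylbut-2-enoate
Product: 19 (3R,4R)-3-[(tert-butyldimethylsilyloxy)methyl]-1-hydroxyoct-6-yn-4-yl (2E)-2-methylbut-2-enoate, via B-alkyl-9-BBN adduct 18 (not isolated)
Conditions: 9-BBN, THF, 0 °C → rt; then H2O2 (30%), aq. NaOAc, 0 °C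
Reagents that add atoms: hydrogen peroxide, OO
Why: Anti-Markovnikov hydroboration–oxidation; 9-BBN takes the terminal vinyl group much faster than the internal alkyne or the conjugated ester.

Step 10
Reactants: 19 (3R,4R)-3-[(tert-butyldimethylsilyloxy)methyl]-1-hydroxyoct-6-yn-4-yl (2E)-2-methylbut-2-enoate
Product: 23 (1R)-1-[(3R)-5-oxooxolan-3-yl]pent-3-yn-1-yl (2E)-2-methylbut-2-enoate, via aldehyde 20 (not isolated), via silyloxy acid 21 (not isolated), via hydroxy acid 22 (not isolated)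
Conditions: TEMPO (20 mol %), PhI(OAc)2 (2.2 equiv), MeCN/H2O, rt; then 1 M HCl, THF, rt
Reagents that add atoms: water, O
Why: Oxoammonium oxidation of the primary alcohol to the acid, then acid-mediated desilylation and spontaneous γ-lactonisation; C12 and C13 are untouched and the lactone can only close onto O16.

Step 11
Reactants: 23 (1R)-1-[(3R)-5-oxooxolan-3-yl]pent-3-yn-1-yl (2E)-2-methylbut-2-enoate; 12 (3E,5R)-5-(tert-butyldimethylsilyloxy)-4-methyl-8-methylidene-9-(trimethylsilyl)non-3-enal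
Product: 26 acyclic (1R,7S,12R,13R)-trienyl tiglate (full name in the list), via alkenylzirconocene chloride 24 (not isolated), via alkenyl(methyl)zinc 25 (not isolated)
Conditions: Cp2Zr(H)Cl (1.05 equiv to 23), CH2Cl2, rt, 1 h; Me2Zn, toluene, −65 °C; (+)-MIB (10 mol %), then 12, −30 °C; aq. NH4Cl
Reagents that add atoms: none
Why: Same hydrozirconation/transmetalation/alkenylzinc addition as step 3 (the alkyne reacts faster than the lactone or the tiglate; the minor regioisomer is removed), with the antipodal ligand giving Re-face attack and C7 as S.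

Step 12
Reactants: 26 acyclic (1R,7S,12R,13R)-trienyl tiglate
Product: 27 labdane-type bicyclic 8(17)-ene (1β-OTBS 7β-OH; full description in the list)
Conditions: [Co(L)Cl] (5 mol %; L = N,N′-bis(3,5-di-tert-butylsalicylidene)ethane-1,2-diaminate), PhSiH3 (10 mol %), benzene, 25 °C, Ar
Reagents that add atoms: none
Why: Proposed new method: [Co(L)H] transfers a hydrogen atom to the 1,1-disubstituted allylsilane alkene (the most reactive site; a protic start is excluded because the β-silyl cation would simply lose silicon), the tertiary C4 radical closes ring A and then ring B by two 6-endo additions through a chair–chair array and the C8 radical hands a C17 hydrogen back to cobalt to give the exocyclic alkene (any Δ8 isomer converges in step 13), the closest known reactions being cobalt–salen hydrogen-atom-transfer cycloisomerisations and hydrogen-atom-initiated radical polyene cyclisations, which form the same bonds in the same order as the enzymatic proton-initiated cyclisation; the C1 silyloxy and C7 hydroxyl groups lie pseudoaxial to avoid A(1,2) strain with the vinylic methyls and so select one face together, giving the trans-decalin with 5β-H, 9β-H, 10α-CH3 and the larger CH2SiMe3 equatorial (4β).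

Step 13
Reactants: 27 labdane-type bicyclic 8(17)-ene
Product: 29 7β-hydroxy-cleroda-4(18)-ene (1β-OTBS; full description in the list), via 7-O-trimethylsilyl ether 28 (not isolated)
Conditions: BF3·OEt2 (0.3 equiv), CH2Cl2 (0.01 M), −78 → −30 °C; Et3N; then 5% aq. citric acid, THF, rt
Reagents that add atoms: none
Why: Proposed new method: the BF3-complexed axial 7-hydroxyl protonates the neighbouring exocyclic alkene at C17, and the C8 cation relays through suprafacial, mutually anti 1,2-shifts (H-9β→C8, 10α-CH3→C9, H-5β→C10, 4α-CH3→C5) to a β-silyl-stabilised C4 cation that irreversibly loses Me3Si+ to the C7 oxygen, a remote Peterson-type elimination whose closest known relatives are BF3-mediated friedo rearrangements of drimane and labdane alkenes and silicon-terminated Wagner–Meerwein shifts; this sets 9α-CH3/C11β, 10β-H and 5α-CH3 stereospecifically and gives only the 4(18)-alkene, the pinacol shift at C8 is disfavoured because H-7 is equatorial, and no free acid remains to isomerise the product.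

Step 14
Reactants: 29 7β-hydroxy-cleroda-4(18)-ene
Product: 31 1β-(tert-butyldimethylsilyloxy)-7-oxo-cleroda-4(18),8(17)-diene, via 7-ketone 30 (not isolated)
Conditions: IBX (4 equiv), 4-methoxypyridine N-oxide (4 equiv), DMSO, 25 → 50 °C
Reagents that add atoms: none
Why: IBX oxidises the alcohol and then dehydrogenates the ketone (Nicolaou dehydrogenation); C9 and C5 are quaternary, so the only β-hydrogens are on C17 and only the exocyclic enone can form.

Step 15
Reactants: 31 1β-(tert-butyldimethylsilyloxy)-7-oxo-cleroda-4(18),8(17)-diene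
Product: 32 1β-hydroxy-7-oxo-cleroda-4(18),8(17)-diene
Conditions: HF·pyridine, pyridine/THF, 0 °C → rt
Reagents that add atoms: none
Why: Buffered fluoride desilylation leaves the lactone, the tiglate and the enone untouched.

Step 16
Reactants: 32 1β-hydroxy-7-oxo-cleroda-4(18),8(17)-diene
Product: 33 1β-isobutyryloxy-7-oxo-cleroda-4(18),8(17)-diene
Conditions: (i-PrCO)2O, Et3N, DMAP, CH2Cl2, 25 °C
Reagents that add atoms: 2-methylpropanoic anhydride, CC(C)C(=O)OC(=O)C(C)C
Why: DMAP-catalysed acylation of the only free hydroxyl, with retention at C1.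

Step 17
Reactants: 33 1β-isobutyryloxy-7-oxo-cleroda-4(18),8(17)-diene
Product: 36 6β-hydroxy ketone (6-epimer of the target), via trimethylsilyl dienol ether 34 (not isolated), via 6β-silyloxy ketone 35 (not isolated)
Conditions: TMSOTf, Et3N, CH2Cl2, −78 → 0 °C; DMDO (1.0 equiv), acetone, −78 °C; aq. citric acid, THF
Reagents that add atoms: dimethyldioxirane, CC1(C)OO1
Why: Rubottom oxidation: soft enolisation is possible only toward C6, and the electron-rich silyl enol ether is oxidised faster than the 4(18)-alkene, from the β-face because the axial 5α- and 9α-methyls shield the α-face, which gives the 6β (6S) alcohol.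

Step 18
Reactants: 36 6β-hydroxy ketone
Product: 37 CNP0148909.1
Conditions: DBU (0.2 equiv), toluene, 25 °C, Ar
Reagents that add atoms: none
Why: Base-mediated α-ketol epimerisation through the enediol: re-protonation at C6 from the open β-face gives the equatorial, hydrogen-bonded 6α-alcohol (6R), and the enone conjugation keeps the carbonyl at C7.

## Compound list

1 | methyl 4,4-dimethoxybutanoate | COC(=O)CCC(OC)OC | starting material
2 | (trimethylsilyl)methylmagnesium chloride | C[Si](C)(C)C[Mg]Cl | starting material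
3 | 5,5-dimethoxy-1-(trimethylsilyl)-2-[(trimethylsilyl)methyl]pentan-2-ol | COC(OC)CCC(O)(C[Si](C)(C)C)C[Si](C)(C)C | intermediate
4 | (5,5-dimethoxy-2-methylidenepentyl)trimethylsilane | COC(OC)CCC(=C)C[Si](C)(C)C | intermediate
5 | 4-[(trimethylsilyl)methyl]pent-4-enal | O=CCCC(=C)C[Si](C)(C)C | intermediate
6 | pent-3-yn-1-ol | CC#CCCO | starting material
7 | triethyl(pent-3-yn-1-yloxy)silane | CC#CCCO[Si](CC)(CC)CC | intermediate
8 | chlorobis(cyclopentadienyl)[(2E)-5-(triethylsilyloxy)pent-2-en-2-yl]zirconium | C/C(=C\CCO[Si](CC)(CC)CC)[Zr](Cl)(C1C=CC=C1)C1C=CC=C1 | intermediate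
9 | methyl[(2E)-5-(triethylsilyloxy)pent-2-en-2-yl]zinc | C/C(=C\CCO[Si](CC)(CC)CC)[Zn]C | intermediate
10 | (3E,5R)-4-methyl-8-methylidene-1-(triethylsilyloxy)-9-(trimethylsilyl)non-3-en-5-ol | C[Si](C)(C)CC(=C)CC[C@@H](O)/C(C)=C/CCO[Si](CC)(CC)CC | intermediate
11 | (3E,5R)-5-(tert-butyldimethylsilyloxy)-4-methyl-8-methylidene-1-(triethylsilyloxy)-9-(trimethylsilyl)non-3-ene | C[Si](C)(C)CC(=C)CC[C@@H](O[Si](C)(C)C(C)(C)C)/C(C)=C/CCO[Si](CC)(CC)CC | intermediate
12 | (3E,5R)-5-(tert-butyldimethylsilyloxy)-4-methyl-8-methylidene-9-(trimethylsilyl)non-3-enal | C[Si](C)(C)CC(=C)CC[C@@H](O[Si](C)(C)C(C)(C)C)/C(C)=C/CC=O | intermediate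
13 | 4-ethenyl-1,3-dioxolan-2-one (vinyl ethylene carbonate) | C=CC1COC(=O)O1 | starting material
14 | pent-3-ynal | CC#CCC=O | intermediate
15 | (2R,3R)-2-ethenylhept-5-yne-1,3-diol | CC#CC[C@@H](O)[C@@H](CO)C=C | intermediate
16 | (2R,3R)-1-(tert-butyldimethylsilyloxy)-2-ethenylhept-5-yn-3-ol | CC#CC[C@@H](O)[C@@H](CO[Si](C)(C)C(C)(C)C)C=C | intermediate
17 | (2R,3R)-1-(tert-butyldimethylsilyloxy)-2-ethenylhept-5-yn-3-yl (2E)-2-methylbut-2-enoate | CC#CC[C@@H](OC(=O)/C(C)=C/C)[C@@H](CO[Si](C)(C)C(C)(C)C)C=C | intermediate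
18 | B-alkyl-9-borabicyclo[3.3.1]nonane from hydroboration of the vinyl group of 17 | CC#CC[C@@H](OC(=O)/C(C)=C/C)[C@@H](CO[Si](C)(C)C(C)(C)C)CCB1C2CCCC1CCC2 | intermediate
19 | (3R,4R)-3-[(tert-butyldimethylsilyloxy)methyl]-1-hydroxyoct-6-yn-4-yl (2E)-2-methylbut-2-enoate | CC#CC[C@@H](OC(=O)/C(C)=C/C)[C@@H](CO[Si](C)(C)C(C)(C)C)CCO | intermediate
20 | (3R,4R)-3-[(tert-butyldimethylsilyloxy)methyl]-1-oxooct-6-yn-4-yl (2E)-2-methylbut-2-enoate | CC#CC[C@@H](OC(=O)/C(C)=C/C)[C@@H](CO[Si](C)(C)C(C)(C)C)CC=O | intermediate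
21 | (3R,4R)-3-[(tert-butyldimethylsilyloxy)methyl]-4-[(2E)-2-methylbut-2-enoyloxy]oct-6-ynoic acid | CC#CC[C@@H](OC(=O)/C(C)=C/C)[C@@H](CO[Si](C)(C)C(C)(C)C)CC(=O)O | intermediate
22 | (3R,4R)-3-(hydroxymethyl)-4-[(2E)-2-methylbut-2-enoyloxy]oct-6-ynoic acid | CC#CC[C@@H](OC(=O)/C(C)=C/C)[C@@H](CO)CC(=O)O | intermediate
23 | (1R)-1-[(3R)-5-oxooxolan-3-yl]pent-3-yn-1-yl (2E)-2-methylbut-2-enoate | CC#CC[C@@H](OC(=O)/C(C)=C/C)[C@H]1COC(=O)C1 | intermediate
24 | chlorobis(cyclopentadienyl){(2E,5R)-5-[(2E)-2-methylbut-2-enoyloxy]-5-[(3R)-5-oxooxolan-3-yl]pent-2-en-2-yl}zirconium | C/C(=C\C[C@@H](OC(=O)/C(C)=C/C)[C@H]1COC(=O)C1)[Zr](Cl)(C2C=CC=C2)C2C=CC=C2 | intermediate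
25 | methyl{(2E,5R)-5-[(2E)-2-methylbut-2-enoyloxy]-5-[(3R)-5-oxooxolan-3-yl]pent-2-en-2-yl}zinc | C/C(=C\C[C@@H](OC(=O)/C(C)=C/C)[C@H]1COC(=O)C1)[Zn]C | intermediate
26 | (1R,3E,5S,7E,9R)-9-(tert-butyldimethylsilyloxy)-5-hydroxy-4,8-dimethyl-12-methylidene-1-[(3R)-5-oxooxolan-3-yl]-13-(trimethylsilyl)trideca-3,7-dien-1-yl (2E)-2-methylbut-2-enoate (clerodane numbering: 1R, 7S, 12R, 13R) | C[Si](C)(C)CC(=C)CC[C@@H](O[Si](C)(C)C(C)(C)C)/C(C)=C/C[C@H](O)/C(C)=C/C[C@@H](OC(=O)/C(C)=C/C)[C@H]1COC(=O)C1 | intermediate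
27 | labdane-type trans-decalin of the antipodal series: 1β-OTBS (1R), 4α-CH3, 4β-CH2SiMe3, 5β-H, 7β-OH (7S), 8(17)-exocyclic alkene, 9β-H (C11 α), 10α-CH3, 12R-tiglate, 13R, 15,16-olide | C[Si](C)(C)C[C@@]1(C)CC[C@@H](O[Si](C)(C)C(C)(C)C)[C@]2(C)[C@@H]1C[C@H](O)C(=C)[C@H]2C[C@@H](OC(=O)/C(C)=C/C)[C@H]1COC(=O)C1 | intermediate
28 | 7-O-trimethylsilyl ether of 29 | C=C1CC[C@@H](O[Si](C)(C)C(C)(C)C)[C@H]2[C@@]1(C)C[C@H](O[Si](C)(C)C)[C@@H](C)[C@]2(C)C[C@@H](OC(=O)/C(C)=C/C)[C@H]1COC(=O)C1 | intermediate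
29 | 1β-(tert-butyldimethylsilyloxy)-7β-hydroxy-12-tigloyloxycleroda-4(18)-en-15,16-olide: 5α-CH3, 8β-H (17-CH3 α), 9α-CH3 (C11 β), 10β-H, 12R, 13R | C=C1CC[C@@H](O[Si](C)(C)C(C)(C)C)[C@H]2[C@@]1(C)C[C@H](O)[C@@H](C)[C@]2(C)C[C@@H](OC(=O)/C(C)=C/C)[C@H]1COC(=O)C1 | intermediate
30 | 1β-(tert-butyldimethylsilyloxy)-7-oxo-12-tigloyloxycleroda-4(18)-en-15,16-olide (8β-H) | C=C1CC[C@@H](O[Si](C)(C)C(C)(C)C)[C@H]2[C@@]1(C)CC(=O)[C@@H](C)[C@]2(C)C[C@@H](OC(=O)/C(C)=C/C)[C@H]1COC(=O)C1 | intermediate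
31 | 1β-(tert-butyldimethylsilyloxy)-7-oxo-12-tigloyloxycleroda-4(18),8(17)-dien-15,16-olide | C=C1CC[C@@H](O[Si](C)(C)C(C)(C)C)[C@H]2[C@@]1(C)CC(=O)C(=C)[C@]2(C)C[C@@H](OC(=O)/C(C)=C/C)[C@H]1COC(=O)C1 | intermediate
32 | 1β-hydroxy-7-oxo-12-tigloyloxycleroda-4(18),8(17)-dien-15,16-olide | C=C1CC[C@@H](O)[C@H]2[C@@]1(C)CC(=O)C(=C)[C@]2(C)C[C@@H](OC(=O)/C(C)=C/C)[C@H]1COC(=O)C1 | intermediate
33 | 1β-isobutyryloxy-7-oxo-12-tigloyloxycleroda-4(18),8(17)-dien-15,16-olide | C=C1CC[C@@H](OC(=O)C(C)C)[C@H]2[C@@]1(C)CC(=O)C(=C)[C@]2(C)C[C@@H](OC(=O)/C(C)=C/C)[C@H]1COC(=O)C1 | intermediate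
34 | 7-(trimethylsilyloxy)-6,8(17)-diene (silyl dienol ether of 33) | C=C1CC[C@@H](OC(=O)C(C)C)[C@H]2[C@@]1(C)C=C(O[Si](C)(C)C)C(=C)[C@]2(C)C[C@@H](OC(=O)/C(C)=C/C)[C@H]1COC(=O)C1 | intermediate
35 | 6β-(trimethylsilyloxy)-7-ketone | C=C1CC[C@@H](OC(=O)C(C)C)[C@H]2[C@@]1(C)[C@H](O[Si](C)(C)C)C(=O)C(=C)[C@]2(C)C[C@@H](OC(=O)/C(C)=C/C)[C@H]1COC(=O)C1 | intermediate
36 | (6S)-6β-hydroxy-1β-isobutyryloxy-7-oxo-12-tigloyloxycleroda-4(18),8(17)-dien-15,16-olide (6-epimer of the target) | C=C1CC[C@@H](OC(=O)C(C)C)[C@H]2[C@@]1(C)[C@H](O)C(=O)C(=C)[C@]2(C)C[C@@H](OC(=O)/C(C)=C/C)[C@H]1COC(=O)C1 | intermediate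
37 | CNP0148909.1: (1R,5R,6R,9R,10R,12R,13R)-6α-hydroxy-1β-isobutyryloxy-7-oxo-12-tigloyloxycleroda-4(18),8(17)-dien-15,16-olide | C=C1CC[C@@H](OC(=O)C(C)C)[C@H]2[C@@]1(C)[C@@H](O)C(=O)C(=C)[C@]2(C)C[C@@H](OC(=O)/C(C)=C/C)[C@H]1COC(=O)C1 | target

## Step count and risks

Total steps: 18. Longest linear sequence: 13 (steps 6–10, then 11–18).

Most likely to fail:

1. Step 13 (backbone rearrangement). The risks are a pinacol-type shift at C8, loss of the allylic hydroxyl, or the cascade stalling at a halimane alkene. Fallback, setting out from 27 and returning at 29: deactivate the C7 oxygen and move the proton source outside the molecule. Acylate 27 with trifluoroacetic anhydride/pyridine to the 7-O-trifluoroacetate F5, whose electron-poor ester neither participates nor supports a pinacol shift. Add TfOH (1.0 equiv) slowly at −78 °C in CH2Cl2 and quench with Et3N; the same shift sequence, ended by loss of silicon, gives the rearranged clerodane trifluoroacetate F6. Brief methanolysis (NaHCO3, MeOH, 0 °C) then gives 29.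

2. Step 12 (hydrogen-atom-initiated bicyclisation). The risks are simple alkene isomerisation, low facial control, or poor regiochemistry in the final hydrogen return. Fallback, setting out from 26 and returning at 27: give the second ring closure a polarity-matched acceptor and run it reductively. Oxidise the C7 allylic alcohol of 26 with MnO2 to the cross-conjugated dienone F1. Cyclise with Fe(acac)3/PhSiH3 in EtOH (hydrogen-atom-initiated Giese bicyclisation ending on the enone) to the bicyclic 7-ketone F2. Convert this with TMSOTf/Et3N into the C7–C8 trimethylsilyl enol ether F3 and oxidise with Pd(OAc)2 (Saegusa–Ito; only the C17 hydrogens can reach the syn arrangement) to the 8(17)-en-7-one F4. A Corey–Bakshi–Shibata reduction (catalyst antipode chosen for 7S) returns 27.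

3. Step 18 (C6 epimerisation). The equilibrium might not favour the 6α-alcohol cleanly. Fallback, setting out from 36 and returning at 37: set C6 by hydride delivery instead of protonation. Oxidise 36 with Dess–Martin periodinane to the 6,7-dione F7. Reduce with Zn(BH4)2 in Et2O at −78 °C; the non-conjugated, more electrophilic C6 carbonyl is attacked from the open β-face, which gives the 6α-alcohol 37 directly.

## Further compounds

F1 | step 12 | (1R,3E,7E,9R)-9-(tert-butyldimethylsilyloxy)-4,8-dimethyl-12-methylidene-5-oxo-1-[(3R)-5-oxooxolan-3-yl]-13-(trimethylsilyl)trideca-3,7-dien-1-yl (2E)-2-methylbut-2-enoate | C[Si](C)(C)CC(=C)CC[C@@H](O[Si](C)(C)C(C)(C)C)/C(C)=C/CC(=O)/C(C)=C/C[C@@H](OC(=O)/C(C)=C/C)[C@H]1COC(=O)C1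
F2 | step 12 | labdane-type bicyclic 7-ketone (1β-OTBS, 4β-CH2SiMe3, 5β-H, 8β-CH3, 9β-H, 10α-CH3, 12R, 13R) | C[Si](C)(C)C[C@@]1(C)CC[C@@H](O[Si](C)(C)C(C)(C)C)[C@]2(C)[C@@H]1CC(=O)[C@H](C)[C@H]2C[C@@H](OC(=O)/C(C)=C/C)[C@H]1COC(=O)C1
F3 | step 12 | C7–C8 trimethylsilyl enol ether of F2 | C[Si](C)(C)C[C@@]1(C)CC[C@@H](O[Si](C)(C)C(C)(C)C)[C@]2(C)[C@@H]1CC(O[Si](C)(C)C)=C(C)[C@H]2C[C@@H](OC(=O)/C(C)=C/C)[C@H]1COC(=O)C1
F4 | step 12 | labdane-type 8(17)-en-7-one (7-ketone corresponding to 27) | C[Si](C)(C)C[C@@]1(C)CC[C@@H](O[Si](C)(C)C(C)(C)C)[C@]2(C)[C@@H]1CC(=O)C(=C)[C@H]2C[C@@H](OC(=O)/C(C)=C/C)[C@H]1COC(=O)C1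
F5 | step 13 | 7-O-trifluoroacetate of 27 | C[Si](C)(C)C[C@@]1(C)CC[C@@H](O[Si](C)(C)C(C)(C)C)[C@]2(C)[C@@H]1C[C@H](OC(=O)C(F)(F)F)C(=C)[C@H]2C[C@@H](OC(=O)/C(C)=C/C)[C@H]1COC(=O)C1
F6 | step 13 | 7-O-trifluoroacetate of 29 | C=C1CC[C@@H](O[Si](C)(C)C(C)(C)C)[C@H]2[C@@]1(C)C[C@H](OC(=O)C(F)(F)F)[C@@H](C)[C@]2(C)C[C@@H](OC(=O)/C(C)=C/C)[C@H]1COC(=O)C1
F7 | step 18 | 1β-isobutyryloxy-6,7-dioxo-12-tigloyloxycleroda-4(18),8(17)-dien-15,16-olide | C=C1CC[C@@H](OC(=O)C(C)C)[C@H]2[C@@]1(C)C(=O)C(=O)C(=C)[C@]2(C)C[C@@H](OC(=O)/C(C)=C/C)[C@H]1COC(=O)C1
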